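Draw the tail of the summer run on a log axis before choosing when to stop this flask, which has the same charge as that run.

| flask | substrate | reagent | remark | time |
|---|---|---|---|---|
| summer | 0.050 M | 0.075 M | the very flask that is asked about, followed so far |  |
| dawn | 0.034 M | 0.075 M | run made earlier |  |
| flask | 0.050 M | 0.0750 M |  | 30 h |

- summer (time / h: single product / %): 1.33: 16.2; 2.50: 21.0; 4.00: 23.6; 8.00: 21.2; 15.0: 17.2
- dawn (time / h: single product / %): 1.33: 14.0; 2.50: 23.1; 4.00: 26.4; 6.00: 25.8; 12.0: 20.3

(each reading ± 1 percentage point)

- time, not beyond 30 h, at which the flask holds most single product
- the amount of single product, in percent of the substrate charged, at that time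
- the first time at which single product reaches 12 %, in the same percent

- what was read earlier has a scatter of 1 percentage point, one standard deviation

My rule of thumb is to treat the tail as pseudo-first-order, so that single product loses equal powers of ten in equal times. Its carried quantity is the decade time, the hours the tail needs to fall tenfold. The summer readings at 8.00 h and 15.0 h give 77.1 h, longer than the limit of 30 h, so by this rule the tail of this flask loses less than a power of ten before that limit. I commit to a peak near the 23.6 % read at 4.00 h in the summer run, and the straight line from zero through the first summer reading crosses 12 % at 0.985 h.

The rule has a border. The limit of 30 h is twice the time of the last summer reading, and the dawn tail gives 57.6 h, a ratio of 1.34 between the two runs. So the decade time is a reading of one stretch of one run, and I trust it little far beyond 15.0 h.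

The forecast says single product “climbs quickly, peaks, then fades slowly” and gives 4.6 h, 23.8 % and 0.9 h, a crossing earlier than mine.

The flask gives its maximum of 23.4 % at 5.18 h and crosses the level at 0.967 h, so the forecast stands within the tolerance and the stop for this flask belongs near 5.18 h.

    substrate + reagent → single product (k = 6.38 × 10⁻⁴ M⁻¹ s⁻¹)
    reagent + single product → bis adduct (k = 2.62 × 10⁻⁴ M⁻¹ s⁻¹)
    reagent + single product → over-reaction product (k = 3.91 × 10⁻⁴ M⁻¹ s⁻¹)
    2 substrate → self-condensation product (k = 7.94 × 10⁻⁴ M⁻¹ s⁻¹)

Run from that maximum, the decade time gives 11.2 % at 30 h, but this flask holds less than that, 7.82 %, so from its top to the limit it falls more steeply than the line. For the neighbouring flask, left until 8.0 h, the same reckoning gives 21.5 %, and that flask holds 22.1 %.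

(All runs come from a simulation on assumed constants, noise included.)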